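**Plan**
- Retrosynthetic cuts, in order: O1–C2 (pyranone C–O, cyclodehydration); C4a–C5 (benzene ring, intramolecular C-acylation of an acylketene); C4–C4a and C8–C8a (two Claisen-type acylations); C2–C3 (Meldrum's acid homologation).
- Enabling feature: the carbocycle C4a–C5–C6–C7–C8–C8a carries oxygen on C5, C7 and C8a and the acyl carbon C4 on C4a. It is a C-acylphloroglucinol, i.e. the Claisen-folded form of a linear poly-β-carbonyl chain whose C5 terminus is at the acid oxidation level, so a dioxinone can serve as a latent acylketene.
- Forward order: C2–C3 is joined (henicosanoic acid + Meldrum's acid) and the C2 ketone is masked as a dioxolane. C8–C8a is joined (acetyl chloride onto trimethyldioxinone), then C4–C4a (keto-dioxinone dianion + Weinreb amide). The benzene ring closes in step 6 and the pyranone ring in step 7.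
- The dioxolane on C2 is kept through the benzannulation, so that C8a/C4 is the only 1,3-diketone offered to magnesium. It is removed in the same acid step that closes the pyranone.
- Stereochemistry: none to set. The target has no stereocentre and no stereogenic double bond, so the achiral compound itself is taken as the single stereoisomer asked for.

Key step: step 6

**Route**

Step 1
Reactants: 1 henicosanoic acid; 2 Meldrum's acid
Product: 4 methyl 3-oxotricosanoate, via acyl Meldrum's acid 3 (not isolated)
Conditions: DCC, DMAP, CH2Cl2, 0 °C → rt; filter, concentrate; MeOH, reflux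
Reagents that add atoms: methanol, CO
Why: Oikawa–Yonemitsu β-keto ester synthesis, in which carbodiimide activation C-acylates Meldrum's acid at C5 to give 3 and boiling methanol opens the dioxanedione with loss of acetone and CO2, forming the C2–C3 bond.

Step 2
Reactants: 4 methyl 3-oxotricosanoate
Product: 5 methyl 2-(2-icosyl-1,3-dioxolan-2-yl)acetate
Conditions: HOCH2CH2OH, p-TsOH·H2O (cat.), toluene, reflux (Dean–Stark)
Reagents that add atoms: ethylene glycol, OCCO
Why: Acid-catalysed ketalisation with azeotropic removal of water masks the C2 ketone as a base-stable dioxolane, so that the acyl donor no longer carries a 1,3-dicarbonyl methylene that would quench the dianion of step 5.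

Step 3
Reactants: 5 methyl 2-(2-icosyl-1,3-dioxolan-2-yl)acetate
Product: 6 2-(2-icosyl-1,3-dioxolan-2-yl)-N-methoxy-N-methylacetamide
Conditions: MeNH(OMe)·HCl, i-PrMgCl, THF, −20 → 0 °C; aq NH4Cl
Reagents that add atoms: N,O-dimethylhydroxylamine hydrochloride, CNOC.Cl
Why: Weinreb amidation of an ester by the chloromagnesium amide of N,O-dimethylhydroxylamine, a weakly basic nucleophile that leaves the dioxolane untouched.

Step 4
Reactants: 7 2,2,6-trimethyl-4H-1,3-dioxin-4-one
Product: 8 2,2-dimethyl-6-(2-oxopropyl)-4H-1,3-dioxin-4-one
Conditions: LiHMDS (1.0 equiv), THF, −78 °C; AcCl (0.5 equiv), −78 °C; aq NH4Cl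
Reagents that add atoms: acetyl chloride, CC(=O)Cl
Why: γ-Deprotonation gives the extended lithium dienolate, which undergoes vinylogous Claisen C-acylation at the exocyclic carbon (future C8) to form C8–C8a; half an equivalent of the chloride is used because the more acidic product consumes a second equivalent of dienolate.

Step 5
Reactants: 8 2,2-dimethyl-6-(2-oxopropyl)-4H-1,3-dioxin-4-one; 6 2-(2-icosyl-1,3-dioxolan-2-yl)-N-methoxy-N-methylacetamide
Product: 9 6-[5-(2-icosyl-1,3-dioxolan-2-yl)-2,4-dioxopentyl]-2,2-dimethyl-4H-1,3-dioxin-4-one
Conditions: 8 (1.6 equiv), LDA (3.3 equiv), THF, −78 °C; then 6 (1.0 equiv) in THF, −78 → −20 °C; aq NH4Cl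
Reagents that add atoms: none
Why: Claisen acylation of a 1,3-dicarbonyl dianion, in which double deprotonation of 8 (ring CH2, then CH3) puts the reactive carbanion on the terminal carbon (future C4a), which adds to the Weinreb amide to give a chelated tetrahedral adduct that resists over-addition and releases the C8a/C4 diketone only on work-up, forming C4–C4a.

Step 6
Reactants: 9 6-[5-(2-icosyl-1,3-dioxolan-2-yl)-2,4-dioxopentyl]-2,2-dimethyl-4H-1,3-dioxin-4-one
Product: 11 2-(2-icosyl-1,3-dioxolan-2-yl)-1-(2,4,6-trihydroxyphenyl)ethan-1-one, via acylketene 10 (not isolated)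
Conditions: Mg(OMe)2 (1.1 equiv, MeOH solution), toluene, rt; distil off MeOH; 110 °C; cold 0.5 M HCl
Reagents that add atoms: none
Why: Proposed new method: Mg(OMe)2 converts the only free 1,3-diketone of 9 (C8a/C4) into a six-membered magnesium chelate whose nucleophilic carbon is C4a, and at about 110 °C the dioxinone then loses acetone by retro-hetero-Diels–Alder reaction to give acylketene 10, whose ketene carbon (future C5) lies five bonds from C4a. The chelated enolate C-acylates the ketene in a 6-(enolendo)-exo-dig closure (the Dieckmann mode with a ketene in place of an ester), forming C4a–C5, and the resulting 2-acylcyclohexane-1,3,5-trione aromatises by triple enolisation to the C-acylphloroglucinol 11. The closest known reaction types are the magnesium-alkoxide-templated Claisen cyclisation of 3,5,7-triketo esters to acylphloroglucinols and the thermolysis of keto-dioxinones to acylketenes that are trapped by O- or C-nucleophiles; new here is their combination in the Claisen sense on a dioxinone. The step needs C4a→C5 acylation to beat O-acylation to a 4-hydroxy-2-pyranone and the C6→C4 aldol mode: magnesium ties up the two enolate oxygens and leaves C4a as the nucleophilic site, the ketene is far more electrophilic than any ketone of the chain, and the dioxolane removes the C2 carbonyl both as an aldol acceptor and as a second chelation site. Any methyl ester (from residual methoxide) or pyranone (from O-trapping) that forms is expected to be funnelled to 11 by the same magnesium methoxide, since both are substrates of the known Claisen cyclisation. No stereocentre is created.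

Step 7
Reactants: 11 2-(2-icosyl-1,3-dioxolan-2-yl)-1-(2,4,6-trihydroxyphenyl)ethan-1-one
Product: 13 5,7-dihydroxy-2-icosyl-4H-chromen-4-one, via 1-(2,4,6-trihydroxyphenyl)tricosane-1,3-dione 12 (not isolated)
Conditions: conc. HCl (cat.), AcOH–H2O (9:1), 90 °C
Reagents that add atoms: none
Why: Acid hydrolysis of the dioxolane unmasks the C2 ketone to give 12, whose 2-hydroxyaryl 1,3-diketone undergoes hemiketalisation by an ortho phenol (6-exo-trig) and dehydration, the closing stage of a Baker–Venkataraman chromone synthesis; the two ortho hydroxyls are equivalent by symmetry, so only one chromone can form.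

**Compound list**
1 | henicosanoic acid | CCCCCCCCCCCCCCCCCCCCC(=O)O | starting material
2 | Meldrum's acid (2,2-dimethyl-1,3-dioxane-4,6-dione) | CC1(C)OC(=O)CC(=O)O1 | starting material
3 | 5-(1-hydroxyhenicosylidene)-2,2-dimethyl-1,3-dioxane-4,6-dione (acyl Meldrum's acid, enol form) | CCCCCCCCCCCCCCCCCCCCC(O)=C1C(=O)OC(C)(C)OC1=O | intermediate
4 | methyl 3-oxotricosanoate | CCCCCCCCCCCCCCCCCCCCC(=O)CC(=O)OC | intermediate
5 | methyl 2-(2-icosyl-1,3-dioxolan-2-yl)acetate | CCCCCCCCCCCCCCCCCCCCC1(CC(=O)OC)OCCO1 | intermediate
6 | 2-(2-icosyl-1,3-dioxolan-2-yl)-N-methoxy-N-methylacetamide | CCCCCCCCCCCCCCCCCCCCC1(CC(=O)N(C)OC)OCCO1 | intermediate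
7 | 2,2,6-trimethyl-4H-1,3-dioxin-4-one | CC1=CC(=O)OC(C)(C)O1 | starting material
8 | 2,2-dimethyl-6-(2-oxopropyl)-4H-1,3-dioxin-4-one | CC(=O)CC1=CC(=O)OC(C)(C)O1 | intermediate
9 | 6-[5-(2-icosyl-1,3-dioxolan-2-yl)-2,4-dioxopentyl]-2,2-dimethyl-4H-1,3-dioxin-4-one (drawn as the diketo tautomer) | CCCCCCCCCCCCCCCCCCCCC1(CC(=O)CC(=O)CC2=CC(=O)OC(C)(C)O2)OCCO1 | intermediate
10 | 8-(2-icosyl-1,3-dioxolan-2-yl)oct-1-ene-1,3,5,7-tetrone (acylketene; reacts as its magnesium enolate) | CCCCCCCCCCCCCCCCCCCCC1(CC(=O)CC(=O)CC(=O)C=C=O)OCCO1 | intermediate
11 | 2-(2-icosyl-1,3-dioxolan-2-yl)-1-(2,4,6-trihydroxyphenyl)ethan-1-one | CCCCCCCCCCCCCCCCCCCCC1(CC(=O)c2c(O)cc(O)cc2O)OCCO1 | intermediate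
12 | 1-(2,4,6-trihydroxyphenyl)tricosane-1,3-dione | CCCCCCCCCCCCCCCCCCCCC(=O)CC(=O)c1c(O)cc(O)cc1O | intermediate
13 | 5,7-dihydroxy-2-icosyl-4H-chromen-4-one | CCCCCCCCCCCCCCCCCCCCc1cc(=O)c2c(O)cc(O)cc2o1 | target

**Step count and risks**

Total steps: 7. Longest linear sequence: 6 steps (1, 2, 3, 5, 6, 7 from henicosanoic acid); step 4 is a one-step branch from the dioxinone.

Steps most likely to fail:

1. Step 6 (the proposed new method). The acylketene may be captured at oxygen (by the enol oxygen or by methoxide) faster than at C4a, and the C6→C4 aldol condensation of the species so formed may then outrun the Claisen closure. The fallback separates ketene generation from ring closure and uses only known reactions. It sets out from 9, which is heated in toluene with excess methanol at 110 °C, so that the acylketene is trapped intermolecularly as methyl 8-(2-icosyl-1,3-dioxolan-2-yl)-3,5,7-trioxooctanoate F1. The crude ester is then treated with magnesium methoxide in methanol (rt to reflux), the established magnesium-templated Claisen cyclisation of a 3,5,7-triketo ester, which expels methanol and returns to the route at 11.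

2. Step 5. Proton transfer from the α-methylene of the Weinreb amide to the strongly basic dianion, followed by β-alkoxide elimination that opens the dioxolane, may compete with C-acylation. The waxy amide may also dissolve poorly at −78 °C. The fallback replaces the Claisen acylation by aldol addition and oxidation. It sets out from 6, which is reduced with DIBAL-H (THF, −78 °C) to 2-(2-icosyl-1,3-dioxolan-2-yl)acetaldehyde F2. The aldehyde is added to the dianion of 8 at −78 °C, where carbonyl addition should be much faster than enolisation, to give racemic 6-[4-hydroxy-5-(2-icosyl-1,3-dioxolan-2-yl)-2-oxopentyl]-2,2-dimethyl-4H-1,3-dioxin-4-one F3. Dess–Martin oxidation (NaHCO3, CH2Cl2) removes the transient stereocentre and returns to the route at 9.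

3. Step 3. Aminolysis of the ester may be slow, because its carbonyl sits next to a quaternary ketal carbon bearing the C20 chain. This would leave room for enolisation with ring-opening of the dioxolane, or for incomplete conversion. The fallback forms the amide bond by coupling instead of aminolysis. It sets out from 5, which is saponified (LiOH, THF–MeOH–H2O; acidification only to pH 4 with citric acid) to 2-(2-icosyl-1,3-dioxolan-2-yl)acetic acid F4. The acid is activated with carbonyldiimidazole in CH2Cl2 and treated with N,O-dimethylhydroxylamine hydrochloride, returning to the route at 6.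

Further compounds
F1 | step 6 | methyl 8-(2-icosyl-1,3-dioxolan-2-yl)-3,5,7-trioxooctanoate | CCCCCCCCCCCCCCCCCCCCC1(CC(=O)CC(=O)CC(=O)CC(=O)OC)OCCO1
F2 | step 5 | 2-(2-icosyl-1,3-dioxolan-2-yl)acetaldehyde | CCCCCCCCCCCCCCCCCCCCC1(CC=O)OCCO1
F3 | step 5 | 6-[4-hydroxy-5-(2-icosyl-1,3-dioxolan-2-yl)-2-oxopentyl]-2,2-dimethyl-4H-1,3-dioxin-4-one (racemic) | CCCCCCCCCCCCCCCCCCCCC1(CC(O)CC(=O)CC2=CC(=O)OC(C)(C)O2)OCCO1
F4 | step 3 | 2-(2-icosyl-1,3-dioxolan-2-yl)acetic acid | CCCCCCCCCCCCCCCCCCCCC1(CC(=O)O)OCCO1
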